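A small charge of substrate meets the gas phase, and the question is how it divides between target and side product.

| setting | spring | autumn | summer | south | south-west |
|---|---|---|---|---|---|
| substrate | 0.014 M (fed, over 50 min) | 0.017 M (fed, over 50 min) | 0.019 M (fed, over 50 min) | 0.015 M | 0.021 M (fed, over 50 min) |
| gas phase | 3.8 mM (held) | 3.8 mM (held) | 3.8 mM (held) | 3.8 mM | 3.8 mM (held) |
| remark | run made earlier; the fed solution adds 0.10 times the starting volume | run made earlier; the fed solution adds 0.10 times the starting volume | run made earlier; the fed solution adds 0.10 times the starting volume | everything together at the start, the whole solution of substrate included, so that from the start the volume is larger by 0.10 times the starting volume | the fed solution adds 0.10 times the starting volume |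
| time |  |  |  | 8.0 h | 8.0 h |

| run | time / h | target / % | side product / % |
|---|---|---|---|
| spring | 0.333 | 1.0 | 0.6 |
| spring | 1.00 | 1.5 | 1.1 |
| spring | 2.00 | 6.9 | 3.4 |
| spring | 3.00 | 8.3 | 4.2 |
| spring | 4.00 | 10.4 | 4.4 |
| autumn | 0.333 | 0 | 0.8 |
| autumn | 0.667 | 0 | 0 |
| autumn | 1.00 | 2.0 | 2.3 |
| autumn | 2.00 | 5.4 | 2.2 |
| autumn | 4.00 | 13.1 | 5.7 |
| summer | 0.833 | 1.7 | 2.6 |
| summer | 1.50 | 3.7 | 0.4 |
| summer | 2.50 | 7.5 | 4.6 |
| summer | 3.00 | 8.8 | 5.3 |
| summer | 4.00 | 11.2 | 6.6 |

(each reading ± 1 percentage point)

- charges are per starting volume, the dose included; the dosed solution carries all of it
- the numbers in the tables scatter by 1 percentage point (one standard deviation)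
- at the start none of the gas phase is in solution
- percentages count the whole charge, also what has not yet gone in

- the flask that ends with the higher share of target in all that became target or side product, or "neither" when 2 percentage points or less lies between them (south / south-west / neither)
- share of target in all that became target or side product, south
- share of target in all that became target or side product, south-west

The ladder of times starts with the feed, over in 50 min, which is far shorter than the run, so this reckoning treats south and south-west alike in that respect. Next comes a lag: the spring run shows 1.5% target at 1.00 h. Then comes the run itself, 8.0 h. The three runs lose a mean fraction by 4.00 h that gives a lifetime of substrate of 21.3 h, the slowest rung and longer than the run, so the flasks should still hold substrate at the end.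

At 4.00 h target reads 10.4%, 13.1% and 11.2% with rising charge, which shows no trend. Side product reads 4.4%, 5.7% and 6.6%, a rise of 2.2 percentage points against a scatter of 1 point per reading. This reckoning takes that rise as scatter, so both rates go as c(substrate), pseudo-first-order with the gas held. Pooled, the three runs give 67.5%: in this reckoning, this share of target in target plus side product, the selectivity s, does not depend on charge. Going round once more, 68.7% of the substrate remains at 8.0 h, but both rates shrink by that same factor, so s stands. This reckoning therefore puts south and south-west at s and says neither.

The forecast differs: south, with 72% for south and 66.5% for south-west. Its ground reads “Side product, as a percentage, rises with charge”.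

The flask gives neither: south 63.8%, south-west 64.3%.

    dissolved gas → decomposed reagent (k = 0.323 h⁻¹)
    substrate → side product (k = 0.0184 h⁻¹)
    substrate + dissolved gas ⇌ target (K = 239 L mol⁻¹, k = 12.4 L mol⁻¹ h⁻¹)
    gas phase ⇌ dissolved gas, rate k4*(csat - [dissolved gas]) (kL = 3.25 h⁻¹)

Both lie under s, south by 3.7 points and south-west by 3.2 points, and a flask like south-west with 0.0084 M of substrate gives 64.8%, close to them. Neither flask is at rest at 8.0 h: south still holds 66.8% of its substrate and south-west 67.9%. South-west read at 20 h has fallen to a share of 57.1%. At 80.0 h south holds 21.5% substrate, target has gone from 21.2% to 21.6%, and side product has grown from 12.0% to 56.9%, which brings the share, lower than s, to 27.5%.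

The numbers in the tables are simulated for an exercise.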